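**Assumptions (one line each).** Iridoid numbering is used throughout: C1 acetal carbon, O2, C3=C4 (C11 on C4), C5=C6, C7, C8 (C10 on C8), C9 ring-fusion CH; the target is (1S,7S,8R,9S). The enantiomer of the acyl-transfer catalyst in Step 7 is assumed to be the one that gives the (S)-ester and must be confirmed by correlation.

## Retrosynthetic overview

1. Target 17 ⇐ valtrate (16) by acetate opening of the C8–C10 spiro-epoxide at C10 (retention at C8).
2. 16 ⇐ dienyl triflate 14 (Stille hydroxymethylation, then acetylation, installs C11 and completes the dienol ether) ⇐ epoxy-enone 13 ⇐ methylidene enone 12.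
3. 12 ⇐ pyranone 9 + alkenylboronate aldehyde 6 by a Rh-catalysed conjugate alkenylation/aldol [3+2] annulation (C8–C9 and C5–C6 bonds; C9 set anti to the anomeric ester).
4. 9 ⇐ furfuryl alcohol (Achmatowicz, then dynamic kinetic acylation that installs the C1 isovalerate at the outset); 6 ⇐ methyl (S)-glycerate acetonide (C7 from the chiral pool).
5. Ring order: pyran first (from a furan), cyclopentene second; C8 oxygen, C11 and C10 acetate last.

## Route

**Step 1**
Reactants: 1, methyl (S)-2,2-dimethyl-1,3-dioxolane-4-carboxylate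
Product: 2, (R)-4-ethynyl-2,2-dimethyl-1,3-dioxolane
Conditions: DIBAL-H, CH2Cl2, −78 °C; then MeOH, K2CO3, Ohira–Bestmann reagent, −78 °C → rt
Reagents that add atoms: dimethyl (1-diazo-2-oxopropyl)phosphonate, COP(=O)(OC)C(=[N+]=[N-])C(C)=O (supplies the terminal alkyne carbon)
Why: One-pot ester half-reduction and Seyferth–Gilbert (Ohira–Bestmann) homologation; the stereocentre (future C7) is untouched, and the descriptor changes S→R only through CIP priorities.

**Step 2**
Reactants: 2, (R)-4-ethynyl-2,2-dimethyl-1,3-dioxolane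
Product: 3, (R)-but-3-yne-1,2-diol
Conditions: Dowex 50W-X8 (H+), MeOH, rt
Reagents that add atoms: none
Why: Acid-catalysed acetonide transketalisation; no bond to the stereocentre is broken.

**Step 3**
Reactants: 3, (R)-but-3-yne-1,2-diol
Product: 4, (R)-1,2-bis(triethylsilyloxy)but-3-yne
Conditions: TESCl (2.3 equiv), imidazole, CH2Cl2, 0 °C → rt
Reagents that add atoms: chlorotriethylsilane, CC[Si](Cl)(CC)CC
Why: Standard bis-silylation; the primary TES is later the aldehyde precursor and the secondary TES protects the C7 oxygen.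

**Step 4**
Reactants: 4, (R)-1,2-bis(triethylsilyloxy)but-3-yne
Product: 5, (R)-2-[3,4-bis(triethylsilyloxy)but-1-en-2-yl]-4,4,5,5-tetramethyl-1,3,2-dioxaborolane
Conditions: (SIMes)CuCl (5 mol %), NaOt-Bu (5 mol %), B2pin2, MeOH (2 equiv), THF, −15 °C
Reagents that add atoms: bis(pinacolato)diboron, CC1(C)OB(OC1(C)C)B1OC(C)(C)C(C)(C)O1
Why: NHC–Cu-catalysed α-selective (Markovnikov) protoboration of a terminal alkyne bearing a propargylic oxygen gives the 1,1-disubstituted alkenyl-Bpin (future C8=C10).

**Step 5**
Reactants: 5, the bis-TES alkenylboronate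
Product: 6, (R)-3-(4,4,5,5-tetramethyl-1,3,2-dioxaborolan-2-yl)-2-(triethylsilyloxy)but-3-enal
Conditions: (COCl)2, DMSO, CH2Cl2, −78 → −30 °C; then i-Pr2NEt, −78 → −20 °C; used crude
Reagents that add atoms: none
Why: Swern conditions cleave and oxidise a primary TES ether directly to the aldehyde while the secondary TES ether and the alkenyl-Bpin survive; low temperature and a hindered base limit epimerisation at the α-silyloxy centre.

**Step 6**
Reactants: 7, furfuryl alcohol
Product: 8, (±)-6-hydroxy-2H-pyran-3(6H)-one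
Conditions: NBS, NaHCO3, NaOAc, THF/H2O (4:1), 0 °C
Reagents that add atoms: water, O
Why: Achmatowicz oxidative ring expansion of the furan to the pyranone lactol, which supplies C1, O2, C3, C4 (as ketone), C5 and C9.

**Step 7**
Reactants: 8, (±)-6-hydroxy-2H-pyran-3(6H)-one
Product: 9, (S)-5-oxo-5,6-dihydro-2H-pyran-2-yl 3-methylbutanoate
Conditions: isovaleric anhydride (1.3 equiv), (S)-benzotetramisole (5 mol %), toluene, 0 °C
Reagents that add atoms: isovaleric anhydride, CC(C)CC(=O)OC(=O)CC(C)C
Why: Dynamic kinetic asymmetric acylation of a rapidly racemising lactol by a chiral isothiourea acyl-transfer catalyst sets C1 (S) and installs the final C1 isovalerate in one operation.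

**Step 8**
Reactants: 9, the (S)-pyranone isovalerate; 6, the alkenylboronate aldehyde (1.5 equiv)
Product: 10, (1S,6R,7aS)-5-hydroxy-7-methylidene-4-oxo-6-(triethylsilyloxy)octahydrocyclopenta[c]pyran-1-yl 3-methylbutanoate (cis-fused; mixture at C4a/C5, both later become sp2 or are eliminated)
Conditions: [Rh(cod)OH]2 (3 mol %), 1,4-dioxane/H2O (10:1), 40 °C
Reagents that add atoms: none
Why: Proposed new method: Rh–OH transmetalates the alkenyl-Bpin, the alkenyl-Rh adds to C9 anti to the pseudo-axial anomeric isovalerate (sets C9 S, same facial bias as annulations and conjugate additions on 6-acyloxy/alkoxy pyranones), and the regiodefined Rh oxa-π-allyl enolate at C5 is trapped intramolecularly by the pendant aldehyde (5-exo aldol, C5–C6) before protonation; closest known chemistry is Hayashi–Miyaura conjugate alkenylation combined with Rh-catalysed conjugate addition–aldol cyclisation and Rh [3+2] annulations of 2-formylarylboronic acids.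

**Step 9**
Reactants: 10, the TES-protected aldol
Product: 11, (1S,6R,7aS)-5,6-dihydroxy-7-methylidene-4-oxooctahydrocyclopenta[c]pyran-1-yl 3-methylbutanoate
Conditions: HF·pyridine, excess pyridine, THF, 0 °C
Reagents that add atoms: none
Why: Buffered fluoride desilylation of a secondary TES ether; the anomeric ester and β-hydroxy ketone tolerate these near-neutral conditions.

**Step 10**
Reactants: 11, the diol
Product: 12, (1S,6S,7aR)-7-methylidene-4-oxo-1,3,4,6,7,7a-hexahydrocyclopenta[c]pyran-1,6-diyl bis(3-methylbutanoate)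
Conditions: isovaleric anhydride (3 equiv), Et3N, DMAP (cat.), CH2Cl2, 0 °C → rt; then DBU (1.1 equiv), 0 °C, short contact
Reagents that add atoms: isovaleric anhydride, CC(C)CC(=O)OC(=O)CC(C)C
Why: Both hydroxyls are acylated and the β-acyloxy ketone undergoes E1cB elimination, giving the C5=C6 enone and leaving the C7 isovalerate in place (acylation does not touch the C7–O bond; descriptor changes are CIP-only).

**Step 11**
Reactants: 12, the methylidene enone
Product: 13, (1S,6S,7R,7aS)-4-oxo-3,4,6,7a-tetrahydro-1H-spiro[cyclopenta[c]pyran-7,2'-oxirane]-1,6-diyl bis(3-methylbutanoate)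
Conditions: DMDO, acetone/CH2Cl2, 0 °C
Reagents that add atoms: dimethyldioxirane, CC1(C)OO1
Why: Electrophilic epoxidation is chemoselective for the isolated 1,1-disubstituted alkene over the electron-poor enone (DMDO avoids Baeyer–Villiger) and occurs anti to the adjacent C7 acyloxy group, placing the C8 oxygen α (sets C8 R).

**Step 12**
Reactants: 13, the epoxy-enone
Product: 14, (1S,6S,7R,7aS)-4-(trifluoromethanesulfonyloxy)-6,7a-dihydro-1H-spiro[cyclopenta[c]pyran-7,2'-oxirane]-1,6-diyl bis(3-methylbutanoate)
Conditions: Comins' reagent (1.3 equiv) premixed with 13, then KHMDS (1.1 equiv), THF, −78 °C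
Reagents that add atoms: N-(5-chloro-2-pyridyl)bis(trifluoromethanesulfonimide), O=S(=O)(N(c1ccc(Cl)cn1)S(=O)(=O)C(F)(F)F)C(F)(F)F
Why: Kinetic α′-deprotonation at C3 (the only enolisable α-carbon) with in situ O-triflation gives the C3=C4 enol triflate, i.e. the dienol ether skeleton; no stereocentre is involved.

**Step 13**
Reactants: 14, the dienyl triflate
Product: 15, 11-O-deacetylvaltrate [(1S,6S,7R,7aS)-4-(hydroxymethyl)-6,7a-dihydro-1H-spiro[cyclopenta[c]pyran-7,2'-oxirane]-1,6-diyl bis(3-methylbutanoate)]
Conditions: Bu3SnCH2OH (1.5 equiv), Pd2(dba)3 (5 mol %), AsPh3 (20 mol %), NMP, rt → 40 °C (no chloride additive)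
Reagents that add atoms: (tributylstannyl)methanol, CCCC[Sn](CCCC)(CCCC)CO
Why: Stille (Kosugi–Migita) hydroxymethylation of an alkenyl triflate installs C11; neutral, halide-free conditions and a weakly donating ligand spare the epoxide, the allylic C7 ester and the acyl acetal.

**Step 14**
Reactants: 15, 11-O-deacetylvaltrate
Product: 16, valtrate [(1S,6S,7R,7aS)-4-(acetoxymethyl)-6,7a-dihydro-1H-spiro[cyclopenta[c]pyran-7,2'-oxirane]-1,6-diyl bis(3-methylbutanoate)]
Conditions: Ac2O, pyridine, DMAP (cat.), CH2Cl2, 0 °C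
Reagents that add atoms: acetic anhydride, CC(=O)OC(C)=O
Why: Standard acetylation of the only free hydroxyl (primary, allylic).

**Step 15**
Reactants: 16, valtrate
Product: 17, 10-acetoxyvaltrathydrin [(1S,6S,7R,7aS)-4,7-bis(acetoxymethyl)-7-hydroxy-1,6,7,7a-tetrahydrocyclopenta[c]pyran-1,6-diyl bis(3-methylbutanoate)]
Conditions: AcOH (3 equiv), Bu4NOAc (1 equiv), MeCN, rt → 35 °C
Reagents that add atoms: acetic acid, CC(=O)O
Why: Buffered carboxylate opening of the 2,2-disubstituted spiro-epoxide by SN2 attack at the primary C10 gives the C10 acetate and the free tertiary C8–OH with retention at C8, mirroring the known nucleophilic opening of valtrate at C10.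

## Compound list

1 | methyl (S)-2,2-dimethyl-1,3-dioxolane-4-carboxylate | COC(=O)[C@@H]1COC(C)(C)O1 | starting material
2 | (R)-4-ethynyl-2,2-dimethyl-1,3-dioxolane | C#C[C@@H]1COC(C)(C)O1 | intermediate
3 | (R)-but-3-yne-1,2-diol | C#C[C@@H](O)CO | intermediate
4 | (R)-1,2-bis(triethylsilyloxy)but-3-yne | C#C[C@@H](O[Si](CC)(CC)CC)CO[Si](CC)(CC)CC | intermediate
5 | (R)-2-[3,4-bis(triethylsilyloxy)but-1-en-2-yl]-4,4,5,5-tetramethyl-1,3,2-dioxaborolane | C=C(B1OC(C)(C)C(C)(C)O1)[C@@H](O[Si](CC)(CC)CC)CO[Si](CC)(CC)CC | intermediate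
6 | (R)-3-(pinacolboryl)-2-(triethylsilyloxy)but-3-enal | C=C(B1OC(C)(C)C(C)(C)O1)[C@@H](O[Si](CC)(CC)CC)C=O | intermediate
7 | furfuryl alcohol | OCc1ccco1 | starting material
8 | (±)-6-hydroxy-2H-pyran-3(6H)-one | OC1OCC(=O)C=C1 | intermediate
9 | (S)-5-oxo-5,6-dihydro-2H-pyran-2-yl 3-methylbutanoate | CC(C)CC(=O)O[C@@H]1OCC(=O)C=C1 | intermediate
10 | (1S,6R,7aS)-5-hydroxy-7-methylidene-4-oxo-6-(triethylsilyloxy)octahydrocyclopenta[c]pyran-1-yl 3-methylbutanoate (C4a/C5 mixture) | O=C1CO[C@@H](OC(=O)CC(C)C)[C@H]2C1C(O)[C@H](O[Si](CC)(CC)CC)C2=C | intermediate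
11 | (1S,6R,7aS)-5,6-dihydroxy-7-methylidene-4-oxooctahydrocyclopenta[c]pyran-1-yl 3-methylbutanoate (C4a/C5 mixture) | O=C1CO[C@@H](OC(=O)CC(C)C)[C@H]2C1C(O)[C@H](O)C2=C | intermediate
12 | (1S,6S,7aR)-7-methylidene-4-oxo-1,3,4,6,7,7a-hexahydrocyclopenta[c]pyran-1,6-diyl bis(3-methylbutanoate) | O=C1CO[C@@H](OC(=O)CC(C)C)[C@H]2C1=C[C@H](OC(=O)CC(C)C)C2=C | intermediate
13 | (1S,6S,7R,7aS)-4-oxo-3,4,6,7a-tetrahydro-1H-spiro[cyclopenta[c]pyran-7,2'-oxirane]-1,6-diyl bis(3-methylbutanoate) | O=C1CO[C@@H](OC(=O)CC(C)C)[C@H]2C1=C[C@H](OC(=O)CC(C)C)[C@]23CO3 | intermediate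
14 | C4 enol triflate of 13 (dienyl triflate) | FC(F)(F)S(=O)(=O)OC1=CO[C@@H](OC(=O)CC(C)C)[C@H]2C1=C[C@H](OC(=O)CC(C)C)[C@]23CO3 | intermediate
15 | 11-O-deacetylvaltrate | OCC1=CO[C@@H](OC(=O)CC(C)C)[C@H]2C1=C[C@H](OC(=O)CC(C)C)[C@]23CO3 | intermediate
16 | valtrate | CC(=O)OCC1=CO[C@@H](OC(=O)CC(C)C)[C@H]2C1=C[C@H](OC(=O)CC(C)C)[C@]23CO3 | intermediate
17 | 10-acetoxyvaltrathydrin | CC(=O)OCC1=CO[C@@H](OC(=O)CC(C)C)[C@H]2C1=C[C@H](OC(=O)CC(C)C)[C@]2(O)COC(C)=O | target

## Summary

**Total steps:** 15 (convergent: 5 for fragment 6, 2 for pyranone 9, 8 after union).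
**Longest linear sequence:** 13 steps (Steps 1–5, then 8–15).

**Three steps most likely to fail, with fallbacks that change the approach**

1. **Step 8 (Rh alkenylation/aldol annulation).** Risks are slow transmetalation of the hindered α-branched alkenyl-Bpin, β-silyloxy elimination from the alkenyl-Rh to an allene, and protonation of the enolate before aldol. Fallback: close the cyclopentene by metathesis instead of aldol. Conjugate-add the alkenyl organometallic derived from an (S)-3-silyloxy-penta-1,4-dien-2-yl unit with TMSCl trapping (regiodefined C4/C5 silyl enol ether), methylenate C5 with Eschenmoser's salt, and form C5=C6 by Grubbs-II RCM with the C7 vinyl group.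

2. **Step 12 (triflation of the epoxy-enone).** Risks are competing γ-deprotonation at C7 with vinylogous opening of the epoxide, and base damage to the acyl acetal. Fallback: introduce C11 as a nucleophile instead of via an enolate. Add (i-PrO)Me2SiCH2MgCl/CeCl3 to the C4 ketone, carry out Tamao oxidation and selective primary acetylation, then dehydrate the tertiary allylic alcohol toward C3 (Burgess reagent) to unveil the dienol ether.

3. **Step 15 (acetolysis of valtrate).** Valtrate is acid-, base- and heat-labile (elimination/aromatisation), and C8 opening or C7-ester participation could compete. Fallback: set C8/C10 at the robust enone stage. Replace Step 11 with OsO4/NMO dihydroxylation of 12 (anti to C7–OiVal), acetylate the primary C10–OH, mask the tertiary C8–OH as a TMS ether, run triflation/Stille/C11 acetylation, and finish with a mild desilylation (Et3N·3HF). This also covers the case where the epoxidation in Step 11 shows poor facial selectivity.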